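Numbering used throughout: C1 lactone carbonyl, C2=C3 enoate, C5 N-CH, C9 spiro carbon, C13 cyclopentane CH, C14 CHMe, C15=C16, C17 carbinol, C18=C19(Cl), C21 OCH2, C23 NCH2.
Cuts: the cis C15=C16 olefin is traced back to a ring alkyne and the macrocycle is opened at C15≡C16. Then C2=C3 (olefin metathesis), N–C23 (allylic amination) and O–C1 (esterification) are cut, leaving a 6-azaspiro[4.5]decane amine, 2-(bromomethyl)acrylic acid and a C16–C21 chloro enyne alcohol. The amine is cut further at N–C5, C4–C5, C5–C6, C8–C9 and C13–C14, and the alcohol at C16–C17.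
Enabling feature: the 15-membered lactone ring (C1, C2, C23, N, C9, C13 to C21, O) holds a single cis CH=CH, C15=C16, between the stereocentres C14 and C17 and across the ring from the ester, so it can be carried as a ring-closed alkyne. N and C14 are cis on the cyclopentane and C17 and C20 are cis on C18=C19, so both alkyne arms point to the same side.
Forward order: cyclopentane (bought), piperidine (N–C5), fragment union (N–C23), tetrahydropyridine (C2=C3, Ru), macrolactone (C15≡C16, Mo), then the Z-olefin and the free carbinol.
Stereochemistry: C13/C14 come from an enamine-catalysed Michael addition, C9 from substrate control (attack anti to the C13 side chain), and C5 from reagent-controlled allylboration followed by SN2 inversion. C17 comes from asymmetric transfer hydrogenation, the C18=C19 geometry from a six-membered lactone, and the C15=C16 geometry from syn hydrogenation.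

Key step: step 19

Remark: 2, 16, 1-propynyllithium and (+)-Ipc2B(allyl) are taken as purchasable. The CIP letters at C14 and C17 change between the alkyne stage (14R,17S) and the alkene stage (14S,17R) only because priorities change; nothing moves in space.

Step 1
Reactants: 1 propanal; 2 1-nitrocyclopentene
Product: 3 (2R)-2-[(1R)-2-nitrocyclopentyl]propanal (syn pair C13/C14; epimer mixture at the nitro-bearing C9)
Conditions: (S)-2-[diphenyl(trimethylsilyloxy)methyl]pyrrolidine (10 mol%), 4-nitrophenol (10 mol%), 1 (3 equiv), toluene, 0 °C to rt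
Reagents that add atoms: none
Why: Enamine-catalysed asymmetric Michael addition of an aldehyde to a nitroalkene, a reaction type that extends to α,β-disubstituted nitroalkenes: the (E)-enamine, open only on the face away from the CPh2(OSiMe3) group, should meet the nitroalkene (ring carbon C12 trans to NO2, as in an (E)-nitroalkene) in the usual synclinal arrangement and give the syn pair C14 (R) and C13 (R), while the mixture at C9 does not matter because that carbon is flattened to a nitronate in step 3.

Step 2
Reactants: 3 (2R)-2-[(1R)-2-nitrocyclopentyl]propanal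
Product: 4 (1R)-1-[(2R)-but-3-yn-2-yl]-2-nitrocyclopentane (epimer mixture at C9)
Conditions: dimethyl (1-diazo-2-oxopropyl)phosphonate, K2CO3, MeOH, 0 °C to rt; pH 7 buffer
Reagents that add atoms: dimethyl (1-diazo-2-oxopropyl)phosphonate, CC(=O)C(=[N+]=[N-])P(=O)(OC)OC
Why: Ohira–Bestmann variant of the Seyferth–Gilbert homologation, whose carbonate/methanol medium is mild enough at low temperature to leave the α-stereocentre C14 in place, the acidic nitroalkane resting as its nitronate until the neutral work-up.

Step 3
Reactants: 4 (1R)-1-[(2R)-but-3-yn-2-yl]-2-nitrocyclopentane; 5 acrolein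
Product: 6 3-{(1S,2R)-2-[(2R)-but-3-yn-2-yl]-1-nitrocyclopentyl}propanal
Conditions: 5 (1.5 equiv), DBU (10 mol%), MeCN, −20 to 0 °C
Reagents that add atoms: none
Why: Base-catalysed Michael addition of a secondary nitronate to an enal, in which the planar C9 should be attacked on the ring face anti to the branched C13 substituent, so that C8 ends trans and the nitro group (the later N) cis to C14, which fixes C9 as S.

Step 4
Reactants: 6 3-{(1S,2R)-2-[(2R)-but-3-yn-2-yl]-1-nitrocyclopentyl}propanal
Product: 7 (1S,2R)-2-[(2R)-but-3-yn-2-yl]-1-(4-methoxybut-3-en-1-yl)-1-nitrocyclopentane (E/Z mixture at the enol ether)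
Conditions: Ph3P(CH2OMe)Cl, KHMDS, THF, 0 °C; then 6, −78 to 0 °C
Reagents that add atoms: (methoxymethyl)triphenylphosphonium chloride, COC[P+](c1ccccc1)(c1ccccc1)c1ccccc1.[Cl-]
Why: Wittig methoxymethylenation, the standard one-carbon homologation of an aldehyde, adds C5 as a masked aldehyde and hides the carbonyl group from the base of step 5, the tertiary nitro group having no α-hydrogen and being inert to the ylide.

Step 5
Reactants: 7 terminal-alkyne enol ether
Product: 9 (1S,2R)-1-(4-methoxybut-3-en-1-yl)-1-nitro-2-[(2R)-pent-3-yn-2-yl]cyclopentane, via lithium acetylide 8 (not isolated)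
Conditions: LiHMDS (1.3 equiv), THF, −78 °C; MeOTf (1.5 equiv), −78 to −20 °C
Reagents that add atoms: methyl trifluoromethanesulfonate, COS(=O)(=O)C(F)(F)F
Why: Deprotonation and C-methylation of a terminal alkyne, run with an amide base and the very reactive MeOTf instead of an alkyllithium (which would attack the nitro group), installs the methyl cap that later leaves as 2-butyne.

Step 6
Reactants: 9 methyl-capped alkyne enol ether
Product: 10 4-{(1S,2R)-1-nitro-2-[(2R)-pent-3-yn-2-yl]cyclopentyl}butanal
Conditions: 1 M aq HCl, THF, rt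
Reagents that add atoms: water, O
Why: Acid-catalysed enol ether hydrolysis through the oxocarbenium ion and the hemiacetal frees the C5 aldehyde under conditions that leave the internal alkyne and the tertiary nitro group alone.

Step 7
Reactants: 10 4-{(1S,2R)-1-nitro-2-[(2R)-pent-3-yn-2-yl]cyclopentyl}butanal
Product: 12 (4S)-7-{(1S,2R)-1-nitro-2-[(2R)-pent-3-yn-2-yl]cyclopentyl}hept-1-en-4-ol, via diisopinocampheylborinate ester 11 (not isolated)
Conditions: (+)-Ipc2B(allyl) (from (−)-α-pinene), Et2O, −78 °C; then 3 M NaOH, 30% H2O2, 0 °C to rt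
Reagents that add atoms: (+)-B-allyldiisopinocampheylborane, C=CCB([C@H]1C[C@H]2C[C@H](C2(C)C)[C@@H]1C)[C@H]1C[C@H]2C[C@H](C2(C)C)[C@@H]1C
Why: Brown asymmetric allylboration through a closed chair transition state, in which the isopinocampheyl groups derived from (−)-α-pinene direct the allyl group to the Re face of the unbranched aldehyde and set C5 as S by reagent control, the remote stereocentres having no influence.

Step 8
Reactants: 12 nitro homoallylic alcohol
Product: 13 (4S)-7-{(1S,2R)-1-nitro-2-[(2R)-pent-3-yn-2-yl]cyclopentyl}hept-1-en-4-yl methanesulfonate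
Conditions: MsCl, Et3N, CH2Cl2, 0 °C
Reagents that add atoms: methanesulfonyl chloride, CS(=O)(=O)Cl
Why: Sulfonylation of a secondary alcohol takes place at oxygen with retention at C5 and turns the carbinol into a leaving group.

Step 9
Reactants: 13 nitro mesylate
Product: 15 (1R,5S,7R)-7-allyl-1-[(2R)-pent-3-yn-2-yl]-6-azaspiro[4.5]decane, via amino mesylate 14 (not isolated)
Conditions: Zn dust (excess), AcOH, THF, rt to 40 °C; filtration, concentration; K2CO3, MeCN, 60 °C
Reagents that add atoms: none
Why: Zinc/acetic acid reduction of a tertiary nitroalkane to the primary amine, which spares alkyne, alkene and mesylate, is followed after basification by a 6-exo-tet intramolecular SN2 displacement that closes the piperidine and inverts C5 from S to R.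

Step 10
Reactants: 16 dihydro-2H-pyran-2,4(3H)-dione
Product: 17 4-chloro-5,6-dihydro-2H-pyran-2-one
Conditions: (COCl)2 (1.2 equiv), DMF (10 mol%), CH2Cl2, 0 °C to rt
Reagents that add atoms: oxalyl chloride, O=C(Cl)C(=O)Cl
Why: Vilsmeier-type conversion of the enol of a cyclic β-keto lactone into the vinylogous acid chloride, as known for tetronic acids and cyclic 1,3-diones, with the six-membered ring forcing the carbonyl carbon (C17) and C20 to be cis on the new C18=C19 bond.

Step 11
Reactants: 17 4-chloro-5,6-dihydro-2H-pyran-2-one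
Product: 19 (5E)-6-chloro-8-hydroxyoct-5-en-2-yn-4-one, via lithium hemiketal alkoxide 18 (not isolated)
Conditions: 1-propynyllithium (1.05 equiv), THF, −78 °C; AcOH in THF, −78 °C
Reagents that add atoms: 1-propynyllithium, CC#C[Li]
Why: 1,2-Addition of an alkynyllithium to a lactone stops after one addition because the hemiketal alkoxide survives at −78 °C until the cold acid quench, and it opens the ring to the δ-hydroxy ynone with the olefin geometry inherited from the ring.

Step 12
Reactants: 19 (5E)-6-chloro-8-hydroxyoct-5-en-2-yn-4-one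
Product: 20 (5E)-6-chloro-8-(triethylsilyloxy)oct-5-en-2-yn-4-one
Conditions: TESOTf (1.05 equiv), 2,6-lutidine, CH2Cl2, −40 °C
Reagents that add atoms: triethylsilyl trifluoromethanesulfonate, CC[Si](CC)(CC)OS(=O)(=O)C(F)(F)F
Why: Silylation of the primary alcohol with a silyl triflate and a non-nucleophilic base (a nucleophilic one could add to the ynone or the β-chloro enone) drains any ring–chain hemiketal equilibrium toward the open-chain ynone.

Step 13
Reactants: 20 TES-protected chloro enynone
Product: 21 (4S,5E)-6-chloro-8-(triethylsilyloxy)oct-5-en-2-yn-4-ol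
Conditions: Ru[(S,S)-TsDPEN](p-cymene) (2 mol%), iPrOH, rt
Reagents that add atoms: none
Why: Noyori asymmetric transfer hydrogenation of an alkynyl ketone, chemoselective for C=O and base-free, in which the alkynyl group takes the place next to the arene ligand so that the (S,S)-catalyst should deliver hydride to the face giving the (S)-propargylic alcohol at C17.

Step 14
Reactants: 21 (4S,5E)-6-chloro-8-(triethylsilyloxy)oct-5-en-2-yn-4-ol
Product: 22 (3E,5S)-5-(tert-butyldimethylsilyloxy)-3-chloro-1-(triethylsilyloxy)oct-3-en-6-yne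
Conditions: TBSCl, imidazole, DMF, rt
Reagents that add atoms: tert-butyldimethylsilyl chloride, CC(C)(C)[Si](C)(C)Cl
Why: Standard imidazole-promoted silylation of a secondary alcohol occurs at oxygen, leaves C17 untouched and gives an ether that lasts until the final step.

Step 15
Reactants: 22 bis-silyl ether
Product: 23 (3E,5S)-5-(tert-butyldimethylsilyloxy)-3-chlorooct-3-en-6-yn-1-ol
Conditions: PPTS (0.2 equiv), MeOH/CH2Cl2, 0 °C
Reagents that add atoms: none
Why: Mild acid methanolysis removes the unhindered primary TES ether much faster than the secondary TBS ether, a standard selectivity between these two silyl groups.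

Step 16
Reactants: 23 chloro enyne alcohol; 24 2-(bromomethyl)acrylic acid
Product: 25 (3E,5S)-5-(tert-butyldimethylsilyloxy)-3-chlorooct-3-en-6-yn-1-yl 2-(bromomethyl)acrylate
Conditions: DIC, DMAP (5 mol%), CH2Cl2, 0 °C
Reagents that add atoms: none
Why: Steglich-type carbodiimide esterification of a primary alcohol, kept cold and low in DMAP so that the allylic bromide is not displaced by the acyl-transfer catalyst.

Step 17
Reactants: 15 spiro piperidine amine; 25 bromomethylacrylate ester
Product: 26 N-alkylated diene diyne: amine 15 carrying on N the CH2C(=CH2)CO2 unit esterified with alcohol 23 (5R,9S,13R,14R,17S)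
Conditions: K2CO3, MeCN, 50 °C
Reagents that add atoms: none
Why: Allylic amination of a hindered secondary amine with a 2-(bromomethyl)acrylate, an electrophile reactive enough for such amines because SN2 and SN2′ attack lead to the same product, forms N–C23 without touching any stereocentre.

Step 18
Reactants: 26 N-alkylated diene diyne
Product: 29 tricyclic diyne ester: spiro-fused 1,2,5,6-tetrahydropyridine-3-carboxylate with C2=C3 closed and both methyl-capped alkynes intact (5R,9S,13R,14R,17S), via tosylate salt of the diene 27 (not isolated), via tosylate salt of the tricycle 28 (not isolated)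
Conditions: p-TsOH·H2O (1.05 equiv), CH2Cl2, rt; RuCl2(=CHPh)(PCy3)(SIMes) (second-generation Grubbs catalyst, 5 mol%), CH2Cl2 (5 mM), 40 °C; aq NaHCO3
Reagents that add atoms: none
Why: Ring-closing olefin metathesis of an ammonium salt, in which the ruthenium carbene loads on the terminal allyl olefin and should close the six-membered ring onto the neighbouring acrylate faster than it can engage the internal, propargylically branched, methyl-capped alkynes, which could only give rings of eight or more members.

Step 19
Reactants: 29 tricyclic diyne ester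
Product: 30 macrocyclic alkyne, C17 TBS ether (15-membered cycloalkyne lactone; 5R,9S,13R,14R,17S)
Conditions: Mo(≡CC6H4-4-OMe)(OSiPh3)3 (10 mol%), MS 5 Å, toluene (2 mM), 80 °C
Reagents that add atoms: none
Why: Ring-closing alkyne metathesis: the molybdenum alkylidyne adds to one methyl-capped alkyne by [2+2] to a metallacyclobutadiene, cycloreversion leaves the substrate bound as a new alkylidyne, and the same sequence on the second alkyne forms C15≡C16, releases 2-butyne and returns the catalyst. The closest known reaction type is the macrocyclisation of methyl-capped diynes with molybdenum alkylidyne silanolate catalysts, which is established for substrates with propargylic silyl ethers, propargylic branching and tertiary amines. The one ring closed is the 15-membered macrolactone (C1, C2, C23, N, C9, C13 to C21, O), closed end to end at a C–C bond under equilibrium control, the sieves taking up 2-butyne so that the equilibrium drains to the monomeric cycloalkyne, a ring large enough to hold the linear C14–C15≡C16–C17 unit without serious strain. No stereocentre is created, and C14 and C17 stay as they are because neither acid nor base is present. The step needs alkyne-over-alkene chemoselectivity, which lies in the alkylidyne itself (enoate, chloroalkene, silyl ether and the hindered amine are ignored), and cyclisation over oligomerisation. The latter rests on high dilution and on the substrate, in which C14 is cis to N on the rigid spiro core and C17 is cis to C20 on C18=C19, so that the two alkyne arms are folded toward each other.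

Step 20
Reactants: 30 macrocyclic alkyne
Product: 31 (15Z)-macrolactone, C17 TBS ether (5R,9S,13R,14S,17R)
Conditions: H2 (1 atm), Pd/CaCO3 poisoned with Pb(OAc)2 (Lindlar catalyst), quinoline, EtOAc, rt
Reagents that add atoms: none
Why: Lindlar semihydrogenation delivers both hydrogens to the same face of the ring alkyne on the poisoned palladium surface and gives the Z-olefin, the alkyne binding far more strongly than the trisubstituted enoate or the chloroalkene.

Step 21
Reactants: 31 (15Z)-macrolactone TBS ether
Product: 32 CNP0129639.4 (5R,9S,13R,14S,17R; 15Z,18E)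
Conditions: TBAF, AcOH (1:1), THF, 0 °C to rt
Reagents that add atoms: none
Why: Fluoride-induced silyl ether cleavage, buffered with acetic acid so that the lactone and the homoallylic ester see no basic fluoride and the doubly allylic carbinol sees no strong acid, frees the C17 hydroxyl group with retention.

Compound list
1 | propanal | CCC=O | starting material
2 | 1-nitrocyclopentene | O=[N+]([O-])C1=CCCC1 | starting material
3 | (2R)-2-[(1R)-2-nitrocyclopentyl]propanal | O=[N+]([O-])C1CCC[C@@H]1[C@@H](C)C=O | intermediate
4 | (1R)-1-[(2R)-but-3-yn-2-yl]-2-nitrocyclopentane | O=[N+]([O-])C1CCC[C@@H]1[C@@H](C)C#C | intermediate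
5 | acrolein | C=CC=O | starting material
6 | 3-{(1S,2R)-2-[(2R)-but-3-yn-2-yl]-1-nitrocyclopentyl}propanal | O=CCC[C@]1(CCC[C@@H]1[C@@H](C)C#C)[N+](=O)[O-] | intermediate
7 | (1S,2R)-2-[(2R)-but-3-yn-2-yl]-1-(4-methoxybut-3-en-1-yl)-1-nitrocyclopentane (E/Z mixture) | COC=CCC[C@]1(CCC[C@@H]1[C@@H](C)C#C)[N+](=O)[O-] | intermediate
8 | lithium acetylide of 7 (not isolated) | COC=CCC[C@]1(CCC[C@@H]1[C@@H](C)C#C[Li])[N+](=O)[O-] | intermediate
9 | (1S,2R)-1-(4-methoxybut-3-en-1-yl)-1-nitro-2-[(2R)-pent-3-yn-2-yl]cyclopentane (E/Z mixture) | COC=CCC[C@]1(CCC[C@@H]1[C@@H](C)C#CC)[N+](=O)[O-] | intermediate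
10 | 4-{(1S,2R)-1-nitro-2-[(2R)-pent-3-yn-2-yl]cyclopentyl}butanal | O=CCCC[C@]1(CCC[C@@H]1[C@@H](C)C#CC)[N+](=O)[O-] | intermediate
11 | diisopinocampheylborinate ester of 12 (not isolated) | C=CC[C@@H](OB([C@H]1C[C@H]2C[C@H](C2(C)C)[C@@H]1C)[C@H]1C[C@H]2C[C@H](C2(C)C)[C@@H]1C)CCC[C@]1(CCC[C@@H]1[C@@H](C)C#CC)[N+](=O)[O-] | intermediate
12 | (4S)-7-{(1S,2R)-1-nitro-2-[(2R)-pent-3-yn-2-yl]cyclopentyl}hept-1-en-4-ol | C=CC[C@@H](O)CCC[C@]1(CCC[C@@H]1[C@@H](C)C#CC)[N+](=O)[O-] | intermediate
13 | methanesulfonate of 12 | C=CC[C@@H](OS(C)(=O)=O)CCC[C@]1(CCC[C@@H]1[C@@H](C)C#CC)[N+](=O)[O-] | intermediate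
14 | amino mesylate (not isolated; acetate salt in the flask) | C=CC[C@@H](OS(C)(=O)=O)CCC[C@]1(CCC[C@@H]1[C@@H](C)C#CC)N | intermediate
15 | (1R,5S,7R)-7-allyl-1-[(2R)-pent-3-yn-2-yl]-6-azaspiro[4.5]decane | C=CC[C@H]1CCC[C@]2(CCC[C@@H]2[C@@H](C)C#CC)N1 | intermediate
16 | dihydro-2H-pyran-2,4(3H)-dione | O=C1CC(=O)CCO1 | starting material
17 | 4-chloro-5,6-dihydro-2H-pyran-2-one | O=C1C=C(Cl)CCO1 | intermediate
18 | lithium 4-chloro-2-(prop-1-yn-1-yl)-5,6-dihydro-2H-pyran-2-olate (not isolated) | CC#CC1([O-])C=C(Cl)CCO1.[Li+] | intermediate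
19 | (5E)-6-chloro-8-hydroxyoct-5-en-2-yn-4-one | CC#CC(=O)/C=C(/Cl)CCO | intermediate
20 | (5E)-6-chloro-8-(triethylsilyloxy)oct-5-en-2-yn-4-one | CC#CC(=O)/C=C(/Cl)CCO[Si](CC)(CC)CC | intermediate
21 | (4S,5E)-6-chloro-8-(triethylsilyloxy)oct-5-en-2-yn-4-ol | CC#C[C@@H](O)/C=C(/Cl)CCO[Si](CC)(CC)CC | intermediate
22 | (3E,5S)-5-(tert-butyldimethylsilyloxy)-3-chloro-1-(triethylsilyloxy)oct-3-en-6-yne | CC#C[C@@H](O[Si](C)(C)C(C)(C)C)/C=C(/Cl)CCO[Si](CC)(CC)CC | intermediate
23 | (3E,5S)-5-(tert-butyldimethylsilyloxy)-3-chlorooct-3-en-6-yn-1-ol | CC#C[C@@H](O[Si](C)(C)C(C)(C)C)/C=C(/Cl)CCO | intermediate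
24 | 2-(bromomethyl)acrylic acid | OC(=O)C(=C)CBr | starting material
25 | (3E,5S)-5-(tert-butyldimethylsilyloxy)-3-chlorooct-3-en-6-yn-1-yl 2-(bromomethyl)acrylate | CC#C[C@@H](O[Si](C)(C)C(C)(C)C)/C=C(/Cl)CCOC(=O)C(=C)CBr | intermediate
26 | N-alkylated diene diyne | C=CC[C@H]1CCC[C@]2(CCC[C@@H]2[C@@H](C)C#CC)N1CC(=C)C(=O)OCC/C(Cl)=C\[C@H](O[Si](C)(C)C(C)(C)C)C#CC | intermediate
27 | p-toluenesulfonate salt of 26 (not isolated) | C=CC[C@H]1CCC[C@]2(CCC[C@@H]2[C@@H](C)C#CC)[NH+]1CC(=C)C(=O)OCC/C(Cl)=C\[C@H](O[Si](C)(C)C(C)(C)C)C#CC.Cc1ccc(cc1)S(=O)(=O)[O-] | intermediate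
28 | p-toluenesulfonate salt of 29 (not isolated) | CC#C[C@@H](O[Si](C)(C)C(C)(C)C)/C=C(/Cl)CCOC(=O)C1=CC[C@H]2CCC[C@]3(CCC[C@@H]3[C@@H](C)C#CC)[NH+]2C1.Cc1ccc(cc1)S(=O)(=O)[O-] | intermediate
29 | tricyclic diyne ester | CC#C[C@@H](O[Si](C)(C)C(C)(C)C)/C=C(/Cl)CCOC(=O)C1=CC[C@H]2CCC[C@]3(CCC[C@@H]3[C@@H](C)C#CC)N2C1 | intermediate
30 | macrocyclic alkyne, C17 TBS ether | C[C@H]1C#C[C@@H](O[Si](C)(C)C(C)(C)C)/C=C(/Cl)CCOC(=O)C2=CC[C@H]3CCC[C@]4(CCC[C@H]14)N3C2 | intermediate
31 | (15Z)-macrolactone, C17 TBS ether | C[C@H]1/C=C\[C@@H](O[Si](C)(C)C(C)(C)C)/C=C(/Cl)CCOC(=O)C2=CC[C@H]3CCC[C@]4(CCC[C@H]14)N3C2 | intermediate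
32 | CNP0129639.4 | C[C@H]1/C=C\[C@@H](O)/C=C(/Cl)CCOC(=O)C2=CC[C@H]3CCC[C@]4(CCC[C@H]14)N3C2 | target

Total step count: 21. Longest linear sequence: 14 steps (steps 1 to 9, then 17 to 21). The side-chain branch (steps 10 to 16) joins at step 17.

Steps most likely to fail

Step 19. Intermolecular metathesis (oligomerisation) may overtake ring closure, or turnover may stall because both alkynes are branched at the propargylic carbon. The fallback makes the C15≡C16 bond between two molecules and closes the ring at the ester. It sets out from 15 and 22 and comes back at 30. N-Alkylation of 15 with methyl 2-(bromomethyl)acrylate (K2CO3, MeCN) should give the diene methyl ester F1. Ring-closing olefin metathesis under the conditions of step 18 then gives the tricyclic methyl ester F2. Alkyne cross-metathesis of F2 with an excess of 22 (same molybdenum catalyst, MS 5 Å, toluene) gives the open-chain alkyne F3. PPTS in MeOH frees the primary alcohol F4, and LiOH in aqueous THF/MeOH gives the seco acid F5. Yamaguchi macrolactonisation (2,4,6-trichlorobenzoyl chloride, Et3N; DMAP, toluene, high dilution) closes the O–C1 bond to 30.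

Step 18. Enyne metathesis of the ruthenium carbene with one of the two methyl-capped alkynes may compete with closure onto the electron-poor 1,1-disubstituted acrylate. The fallback reverses the order of the two metatheses. It sets out from 26 and comes back at 30. The molybdenum alkylidyne of step 19, which ignores terminal and 1,1-disubstituted alkenes, should close 26 to the macrocyclic alkyne diene F6. Olefin metathesis of the tosylate salt of F6 then closes C2=C3. At that point the ruthenium carbene faces only one alkyne, tied into the ring between two branched carbons.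

Step 11. The acetylide may deprotonate the lactone at C20 and trigger eliminative ring opening. A second addition may follow premature collapse of the hemiketal alkoxide, or attack may occur at the chlorine-bearing carbon. The fallback adds the alkyne at the aldehyde oxidation level. It sets out from 17 and comes back at 20. DIBAL-H (1 equiv, CH2Cl2, −78 °C) should give the lactol F7. 1-Propynylmagnesium bromide (2.5 equiv, THF, −78 to 0 °C) adds to its open form to give the racemic diol F8. TESCl and imidazole (CH2Cl2, −20 °C) silylate the primary hydroxyl group selectively to the racemic mono-TES ether F9. MnO2 (CH2Cl2, rt) oxidises the doubly activated secondary alcohol to 20.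

Further compounds
F1 | step 19 | methyl 2-({(1R,5S,7R)-7-allyl-1-[(2R)-pent-3-yn-2-yl]-6-azaspiro[4.5]decan-6-yl}methyl)acrylate | C=CC[C@H]1CCC[C@]2(CCC[C@@H]2[C@@H](C)C#CC)N1CC(=C)C(=O)OC
F2 | step 19 | tricyclic methyl ester with the C14 pentynyl side chain | COC(=O)C1=CC[C@H]2CCC[C@]3(CCC[C@@H]3[C@@H](C)C#CC)N2C1
F3 | step 19 | open-chain C15≡C16 alkyne, C1 methyl ester, C17 TBS ether, C21 TES ether | COC(=O)C1=CC[C@H]2CCC[C@]3(CCC[C@@H]3[C@@H](C)C#C[C@@H](O[Si](C)(C)C(C)(C)C)/C=C(/Cl)CCO[Si](CC)(CC)CC)N2C1
F4 | step 19 | open-chain C21 alcohol, C1 methyl ester | COC(=O)C1=CC[C@H]2CCC[C@]3(CCC[C@@H]3[C@@H](C)C#C[C@@H](O[Si](C)(C)C(C)(C)C)/C=C(/Cl)CCO)N2C1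
F5 | step 19 | seco acid | OC(=O)C1=CC[C@H]2CCC[C@]3(CCC[C@@H]3[C@@H](C)C#C[C@@H](O[Si](C)(C)C(C)(C)C)/C=C(/Cl)CCO)N2C1
F6 | step 18 | macrocyclic alkyne still carrying the C5 allyl group and the C2 exo-methylene group | C[C@H]1C#C[C@@H](O[Si](C)(C)C(C)(C)C)/C=C(/Cl)CCOC(=O)C(=C)CN2[C@@H](CC=C)CCC[C@]23CCC[C@H]13
F7 | step 11 | 4-chloro-5,6-dihydro-2H-pyran-2-ol | OC1C=C(Cl)CCO1
F8 | step 11 | racemic (5E)-6-chlorooct-5-en-2-yne-4,8-diol | CC#CC(O)/C=C(/Cl)CCO
F9 | step 11 | racemic (5E)-6-chloro-8-(triethylsilyloxy)oct-5-en-2-yn-4-ol | CC#CC(O)/C=C(/Cl)CCO[Si](CC)(CC)CC
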